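I began with a subtraction: the charge minus the solid substrate still read is the loss.

- elm: solid substrate 0.050 M; the very flask that is asked about, followed so far
- flask: solid substrate 0.050 M; time 30 min

- elm (time / min: solid substrate / %, target / %): 1.00: 97.2, 1.1; 2.00: 94.6, 1.8; 3.00: 93.4, 1.6; 4.00: 93.4, 4.1; 5.00: 92.1, 4.9; 6.00: 92.0, 6.6

(standard deviation of a reading: 0.5 percentage points)

* part of the solid substrate that has turned into other species by 30 min (what has only dissolved does not count)
* the target standing at 30 min, as a percentage of the solid substrate charged
* amount of target if the flask were left three thousand times as long, in percent of the solid substrate charged

A note for whoever takes over this flask. At 6.00 min it read 92.0% solid substrate and 6.6% target. Averaged in successive pairs of readings, the loss reads 4.10%, 6.60% and 7.95%. The second rise is 0.540 of the first, so if later rises keep that ratio, they sum to a limit of 9.53%. I call that limit, per volume, the cap; it reads 4.77 mM, the concentration the solid can lose. I guessed it was an equilibrium limit (thermodynamic control).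

The readings leave a mean gap of 2.87% between loss and target, which I took as dissolved material. So I expected target near 6.67% at 30 min, with solid still lying there. Do not add solid substrate: I took the cap as a concentration.

The forecast said 28% conversion, 26% target and 90% eventually, on “near zero-order behaviour while solid remains”. Its target is higher than mine.

The flask gave 7.96% conversion and 7.96% target at 30 min, and 7.98% target at the very long time.

solid substrate ⇌ starting material, rate k1*(cs1 - [starting material]) while solid is left; crystals form when [starting material] > cs1 (solubility = 1.90 mM, k = 0.0210 s⁻¹); starting material ⇌ target (K = 2.10, k = 0.0120 s⁻¹) At 30 min this flask still held solid substrate at 88.2% of the charge, with 3.80% dissolved as starting material. This flask's loss was 11.8%, beside the 9.53% that my cap of 4.77 mM, taken from scattered readings, makes of this charge. In the neighbour flask with 0.020 M of solid substrate, the same cap is 23.8% of the charge, and at 30 min that flask had lost 29.4%.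

The runs come from a simulation with constants of no real substance; scatter was added.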